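I began from the balance that a closed flask cannot break: the starting complex charged is found later as starting complex, complex with one exchanged, complex with two exchanged or isomer of the product.

| setting | south-west | north-west | west | Tuesday's | Saturday's |
|---|---|---|---|---|---|
| starting complex | 0.055 M | 0.10 M | 0.077 M | 0.077 M | 0.040 M |
| incoming ligand | 0.0924 M | 0.0924 M | 0.051 M | 0.0924 M | 0.0500 M |
| temperature | 20 °C | 31 °C | 20 °C | 25 °C | 25 °C |
| remark | run made earlier | run made earlier | run made earlier |  |  |
| time |  |  |  | 8.0 h | 8.0 h |

| run | time / h | complex with one exchanged / % | complex with two exchanged / % |
|---|---|---|---|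
| south-west | 0.667 | 32 | 2 |
| south-west | 1.33 | 39 | 5 |
| south-west | 2.00 | 43 | 7 |
| south-west | 2.50 | 40 | 6 |
| south-west | 3.00 | 40 | 8 |
| south-west | 4.00 | 36 | 10 |
| north-west | 0.333 | 26 | 2 |
| north-west | 0.500 | 30 | 4 |
| north-west | 0.833 | 29 | 2 |
| north-west | 1.33 | 27 | 2 |
| north-west | 2.50 | 27 | 2 |
| north-west | 4.00 | 26 | 4 |
| west | 0.333 | 11 | 0 |
| west | 1.00 | 20 | 0 |
| west | 2.00 | 26 | 0 |
| west | 3.00 | 25 | 1 |
| west | 4.00 | 26 | 3 |

(scatter of a reading: 1.5 percentage points)

- reactions considered so far: starting complex + incoming ligand <-> leaving ligand + complex with one exchanged; complex with one exchanged <-> isomer of the product; complex with one exchanged + incoming ligand <-> leaving ligand + complex with two exchanged; incoming ligand -> decomposed reagent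

- the flask that ends with the higher share of complex with one exchanged in all that became complex with one exchanged or complex with two exchanged or isomer of the product, or "neither" when 2 percentage points or less lies between them (Tuesday's / Saturday's / neither)
- share of complex with one exchanged in all that became complex with one exchanged or complex with two exchanged or isomer of the product, Tuesday's
- share of complex with one exchanged in all that became complex with one exchanged or complex with two exchanged or isomer of the product, Saturday's

Two numbers in the south-west run did not seem to go together: it held more incoming ligand than starting complex, 0.0924 M against 0.055 M, so starting complex was the limiting reagent of the first exchange, yet the two exchanged complexes together read 46.0% after 4.00 h. The balance cleared this up, since the missing 54.0% must be starting complex or isomer of the product, neither of them read, and the sum of the readings had not grown since the 50.0% of 2.00 h; I took the south-west flask to be near a balance of its reversible steps.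

Each exchange swaps one ligand for another, so at one temperature its equilibrium depends on the proportion of the charges and not their scale, and the isomerisation and the first-order decay of ligand are scale-free too. I therefore carried Tuesday's 1.20 against Saturday's 1.25: the charge ratio r, incoming ligand charged per starting complex charged. The readings of complex with one exchanged in the west run, colder and with incoming ligand close to Saturday's, stopped rising by 2.00 h, earlier than the 8.0 h asked, so I expected both flasks near balance, and with r at 1.20 and 1.25 my own answer was neither.

The forecast said Saturday's, with 72% for Tuesday's and 78% for Saturday's, on the ground that “Saturday is about half as concentrated, so it makes less bis”.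

The flasks gave neither: 47.2% for Tuesday's and 47.4% for Saturday's.

    starting complex + incoming ligand ⇌ leaving ligand + complex with one exchanged (K = 1.60, k = 0.200 /M/min, Ea = 61.0 kJ/mol, ΔH = −51.0 kJ/mol)
    complex with one exchanged ⇌ isomer of the product (K = 0.930, k = 0.00760 /min, Ea = 89.0 kJ/mol, ΔH = −31.0 kJ/mol)
    complex with one exchanged + incoming ligand ⇌ leaving ligand + complex with two exchanged (K = 0.360, k = 0.0420 /M/min, Ea = 55.0 kJ/mol, ΔH = −48.0 kJ/mol)
    incoming ligand → decomposed reagent (k = 0.00110 /min, Ea = 105 kJ/mol)
    (constants at 25 °C)

Tuesday's flask with r of 1.20 ended with starting complex at 38.4%, and Saturday's with r of 1.25 at 38.1%. Tuesday's share stands where it does because isomer of the product falls back to complex with one exchanged: Tuesday's run without that way back ends at 9.58% instead of 47.2%. Saturday's recipe with 0.085 M of incoming ligand has r of 2.12, higher than the 1.25 of Saturday's and the 1.20 of Tuesday's, which points to less starting complex and more complex with two exchanged; that flask gave 24.0% and 11.1%, against 38.1% and 5.34% in Saturday's, and a share of 44.2%.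

The numbers in the tables come from a simulation for an exercise, noise included.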